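You cannot get a Michaelis constant out of the spring run, which stops at 16.7 % of X. Here are the flasks, that run and what is asked.

| setting | spring | red | violet |
|---|---|---|---|
| Q | 11 mM | 11 mM | 11 mM |
| G | 2 equiv | 2.00 equiv | 2.00 equiv |
| D | 0.4 mol% | 0.2 mol% | 0.2 mol% |
| E | 15 µM | 15 µM | 15 µM |
| temperature | 80 °C | 80 °C | 110 °C |
| remark | run made earlier |  |  |
| time |  | 8.0 min | 8.0 min |

spring run (percent of the Q charged)

| time / s | X / % | Q / % |
|---|---|---|
| 15.0 | 3.3 | 97.3 |
| 30.0 | 6.2 | 93.8 |
| 40.0 | 7.5 | 92.9 |
| 60.0 | 10.2 | 88.6 |
| 80.0 | 14.4 | 85.1 |
| 90.0 | 16.7 | 84.1 |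

(scatter of a reading: 0.5 percentage points)

- the earlier runs do not show what temperature does; that part of a forecast is a guess
- no earlier run changes the charge of D; that part of a forecast is a guess

* the flask that comes out highest in amount of X, in percent of the Q charged, or "all alike" when all lie within 1.5 percentage points (red / violet / all alike)
* X at the end, in percent of the Q charged, red
* X at the end, in percent of the Q charged, violet

Read the table across first. X and Q add up to 100.6 % in the first row and 100.8 % in the last, so X accounts for the Q lost, within the scatter.

Now read it down, dividing X by the loading of D and by the time. The row at 15.0 s gives 0.550 /s, the row at 60.0 s gives 0.425 /s, and the last row gives 0.464 /s. These readings do not fall steadily, since the last value is higher than the one before it, so you cannot read the order in Q. Keep the last value, a reading with its scatter, as the turnover frequency: rounds per D charged, per second, averaged over the run.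

It can still bracket a longer flask, if the catalyst keeps working. Multiply it by the loading and the time, and call that the dose. With a steady rate (zero order in Q), X equals the dose. With a first-order rate that starts at the same value, the law integrates to X = 1 − exp(−dose). At that same starting rate, the integrated Michaelis–Menten curve runs between these two.

Red has half the D. No earlier run tests whether the rate follows D, so I assume it does. Red's dose is 0.445, which gives 44.5 % or 35.9 %, and I commit to the middle, 40.2 %. For violet the readings show nothing about temperature, so I guess a turnover frequency 8 times higher. That gives a dose of 3.56 and, by the first-order form, 97.2 %, so I expect violet to come out higher than red.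

The forecast also names violet, with 82 % there and 32 % in red, below my figure, hedging on the thought “If E poisons D”.

The flasks give 40.3 % in red and 88.9 % in violet, so violet is highest.

    G + D → J (k = 9170 /M/min, Ea = 44.0 kJ/mol)
    X + D ⇌ Xi + D, rate k2*[D]*[X] forward; the back reaction follows from the equilibrium constant (K = 6.00, k = 2120 /M/min, Ea = 55.0 kJ/mol, ΔH = −10.0 kJ/mol)
    Q + J → Jy (k = 17900 /M/min, Ea = 46.0 kJ/mol)
    Ly ⇌ D + X (K = 0.0252 M, k = 190 /min, Ea = 91.0 kJ/mol, ΔH = −50.0 kJ/mol)
    D + E ⇌ Dz, settled at all times (K = 55000 /M, ΔH = −66.0 kJ/mol)
    G + Ly ⇌ Wu, settled at all times (K = 26.9 /M, ΔH = −29.0 kJ/mol)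
    Jy → Z + Ly (k = 72.8 /min, Ea = 97.0 kJ/mol)
    (constants at 80 °C)

Red's 40.3 % lies inside the bracket. Its mean turnover frequency is 0.419 /s, lower than the spring value. At 8.00 min in red, Jy, which holds Q, stands at 32.4 % of the catalyst charged, more than J at 20.5 %. Now take the spring recipe left for 8.0 min. Its dose is 0.891, so the bracket runs from 59.0 % to 89.1 %, and that flask stands at 70.9 %.

The runs stem from a simulated flask for an exercise; the scatter is artificial.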